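(The earlier runs and the new flask come from a simulation from invented constants.)

| flask | substrate | coupling partner | remark | time |
|---|---|---|---|---|
| north | 0.50 M | 0.50 M | run made earlier |  |
| north-west | 0.34 M | 0.50 M | run made earlier |  |
| east | 0.75 M | 0.50 M | run made earlier |  |
| winter | 0.50 M (in portions, 3, over 50 s) | 0.500 M | first portion at the start, last at 50 s | 2.0 min |
| autumn | 0.50 M | 0.500 M (fed, over 50 s) | all else is in the flask from the start; the feed brings no volume worth counting | 2.0 min |
| midnight | 0.50 M (fed, over 50 s) | 0.500 M | all else is in the flask from the start; the feed brings no volume worth counting | 2.0 min |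
| dusk | 0.50 M | 0.500 M (fed, over 5.0 s) | all else is in the flask from the start; the feed brings no volume worth counting | 2.0 min |
| noon | 0.50 M | 0.500 M | everything together at the start | 2.0 min |

| run | time / s | tris adduct / % | bis adduct / % | substrate / % |
|---|---|---|---|---|
| north | 25.0 | 8.7 | 12.3 | 37.5 |
| north | 50.0 | 7.4 | 13.8 | 38.3 |
| north | 80.0 | 8.4 | 12.9 | 36.6 |
| north | 90.0 | 11.0 | 12.2 | 37.1 |
| north | 120 | 9.7 | 15.0 | 38.3 |
| north-west | 10.0 | 13.2 | 13.2 | 33.4 |
| north-west | 20.0 | 18.0 | 15.9 | 26.1 |
| north-west | 30.0 | 18.6 | 18.7 | 23.3 |
| north-west | 50.0 | 20.3 | 18.9 | 24.5 |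
| north-west | 80.0 | 21.0 | 17.7 | 21.8 |
| east | 15.0 | 2.9 | 8.2 | 51.6 |
| east | 30.0 | 2.7 | 8.1 | 52.3 |
| east | 40.0 | 2.1 | 8.4 | 50.7 |
| east | 60.0 | 3.9 | 7.8 | 52.1 |
| east | 80.0 | 3.4 | 7.7 | 51.1 |

(readings scatter by 1 percentage point)



- the flask that comes out highest in amount of tris adduct, in percent of the substrate charged, or "all alike" when all lie within 1.5 percentage points (winter / autumn / midnight / dusk / noon / all alike)
- tris adduct at the end, in percent of the substrate charged, winter
- tris adduct at the end, in percent of the substrate charged, autumn
- tris adduct at the end, in percent of the substrate charged, midnight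
- tris adduct at the end, in percent of the substrate charged, dusk
- tris adduct at the end, in percent of the substrate charged, noon

**Step 1.** I began by counting. A tris adduct holds 3 coupling partner, so the partner charge divided by 3, taken per substrate charged, is the tris ceiling: 33.3% in each of the five flasks asked about.

**Step 2.** The north run stood flat from 25.0 s with 38.3% of its substrate left at the last reading. I therefore took the partner as the limiting reagent.

**Step 3.** I read each run as a share of its own ceiling. The north run averaged 27.1% at 1.00 partner per substrate. The north-west run, at 1.47, read 42.8%. So the share rose with partner per substrate.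

**Step 4.** One end was plain. Noon, dusk and autumn reach 1.00 partner per substrate charged at most, so I put them at the north share, near 9.02%.

**Step 5.** The other end was winter. Its first portion met 3.00 partner per substrate, more than the north-west run had. The next portion came after 25.0 s, about the time by which the north run stood flat. I therefore expected winter above the north-west share, so above 14.3%.

**Step 6.** Midnight joined the two ends. By 25.0 s its feed had brought half of the substrate, while winter had received a third. That is 2.00 partner per substrate, less than in winter, so I placed midnight below winter.

**The forecast.** It named winter, with winter 20.3%, midnight 18.8%, and autumn, dusk and noon 9% each. It added “Winter and midnight are close”. My reckoning also placed midnight below winter, but it gave midnight no figure.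

**The result.**

    substrate + coupling partner → mono adduct + by-product (k = 0.480 L mol⁻¹ s⁻¹)
    coupling partner + mono adduct → bis adduct + by-product (k = 0.390 L mol⁻¹ s⁻¹)
    coupling partner + bis adduct → tris adduct + by-product (k = 0.760 L mol⁻¹ s⁻¹)
    2 coupling partner → homo dimer (k = 0.0310 L mol⁻¹ s⁻¹)

Winter gave 18.5%, more than any other flask, and midnight gave 12.8% against the forecast's 18.8%. Autumn gave 10.3%, dusk 9.52% and noon 9.12%. Winter already held 18.4% tris adduct at 0.833 min, just before its last portion. Against the ceiling, winter reached 55.6% and midnight 38.4%. A neighbouring winter flask, charged with 0.30 M of substrate, has a ceiling of 55.6%. It gave 29.6%, a share of 53.2%.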